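**Plan**

1. Locants used here: ring carbons C1 (lactone O–CH) to C14 (lactone CH), C15 lactone α-carbon, C16 C=O, C17 exocyclic CH2. The retrosynthesis removes the acetyl group and the oxirane oxygen (C10/C11), then cuts the ring bond C11–C12, then the lactone (C1–C14 and O–C16), then C8–C9 of the chain.
2. Enabling feature: in the 14-membered ring the carbinol carbon C12 sits next to C11 of the (E)-trisubstituted C10=C11 unit (later the oxirane). This cyclic (E)-2-methylallylic alcohol lets the ring close by adding a C11 alkenylmetal to a C12 aldehyde.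
3. Forward: the C1–C11 chain comes from geraniol and propyne (allylic oxidation, propargylation, hydrozirconation–iodination), and the C12–C17 piece from Morita–Baylis–Hillman chemistry. The cis-fused α-methylene-γ-lactone is made first by chromium-catalysed 2-(alkoxycarbonyl)allylation/lactonisation. The carbocycle is closed last by an intramolecular asymmetric Nozaki–Hiyama–Kishi reaction, and epoxidation and acetylation finish.
4. Stereochemistry: C1/C14 come from the catalyst-controlled syn allylation (chair transition state of the (Z)-allylchromium). C12 comes from the ligand-controlled ring closure. C10/C11 come from the matched Sharpless epoxidation directed by the C12 hydroxyl. Olefin geometries come from geraniol (C2, C6) and syn-hydrozirconation (C10).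

Key step: step 13

Remark: the oxirane is handled as functionality of the C10=C11 olefin and is put in by hydroxyl-directed epoxidation once lactone and carbocycle are in place; aldehyde 13 is taken as a commercial compound.

**Route**

Step 1
Reactants: 1 geraniol
Product: 2 tert-butyl{[(2E)-3,7-dimethylocta-2,6-dien-1-yl]oxy}dimethylsilane
Conditions: TBSCl, imidazole, DMF, 0 °C → rt
Reagents that add atoms: tert-butyldimethylsilyl chloride, CC(C)(C)[Si](C)(C)Cl
Why: Imidazole-promoted silyl ether formation masks the primary allylic hydroxyl against the organolithium and zirconium hydride steps that follow; no stereocentre is formed.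

Step 2
Reactants: 2 tert-butyl{[(2E)-3,7-dimethylocta-2,6-dien-1-yl]oxy}dimethylsilane
Product: 3 (2E,6E)-8-[(tert-butyldimethylsilyl)oxy]-2,6-dimethylocta-2,6-dien-1-ol
Conditions: SeO2 (cat.), t-BuOOH, salicylic acid (cat.), CH2Cl2, rt
Reagents that add atoms: tert-butyl hydroperoxide, CC(C)(C)OO (oxygen carried over by catalytic selenium dioxide, O=[Se]=O)
Why: Selenium dioxide allylic oxidation (ene reaction, then [2,3]-sigmatropic shift) should attack the electron-richer terminal olefin at its (E)-methyl group, giving the C8 alcohol with the 6E geometry kept, while the C2=C3 olefin is deactivated by the allylic silyloxy group.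

Step 3
Reactants: 3 (2E,6E)-8-[(tert-butyldimethylsilyl)oxy]-2,6-dimethylocta-2,6-dien-1-ol
Product: 4 {[(2E,6E)-8-bromo-3,7-dimethylocta-2,6-dien-1-yl]oxy}(tert-butyl)dimethylsilane
Conditions: CBr4, PPh3, CH2Cl2, 0 °C
Reagents that add atoms: carbon tetrabromide, BrC(Br)(Br)Br
Why: Appel bromination converts the primary allylic alcohol into the bromide under neutral conditions, without allylic transposition and without loss of the silyl ether.

Step 4
Reactants: 4 {[(2E,6E)-8-bromo-3,7-dimethylocta-2,6-dien-1-yl]oxy}(tert-butyl)dimethylsilane; 5 propyne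
Product: 8 tert-butyl{[(2E,6E)-3,7-dimethyldodeca-2,6-dien-10-yn-1-yl]oxy}dimethylsilane, via 1,3-dilithiopropyne 6 (not isolated), via lithium acetylide 7 (not isolated)
Conditions: 5, n-BuLi (2 equiv), TMEDA, Et2O–hexane, −78 → 0 °C; then 4, −78 → −20 °C; then MeI, THF–DMPU, −20 °C → rt
Reagents that add atoms: iodomethane, CI
Why: In this propargyl-dianion alkylation the sp3 carbon of 1,3-dilithiopropyne is the more nucleophilic site and should displace the primary allylic bromide by SN2 (C8–C9 bond), after which the remaining acetylide 7 is C-methylated by iodomethane; both olefin geometries are untouched.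

Step 5
Reactants: 8 tert-butyl{[(2E,6E)-3,7-dimethyldodeca-2,6-dien-10-yn-1-yl]oxy}dimethylsilane
Product: 10 tert-butyl{[(2E,6E,10E)-11-iodo-3,7-dimethyldodeca-2,6,10-trien-1-yl]oxy}dimethylsilane, via alkenylzirconocene 9 (not isolated)
Conditions: Cp2Zr(H)Cl (excess), THF, rt → 45 °C; then I2, 0 °C
Reagents that add atoms: iodine, II
Why: Hydrozirconation–iodination: syn addition of Zr–H to the internal alkyne with excess reagent should equilibrate the metal to the less hindered, methyl-bearing carbon C11, and iodinolysis with retention gives the (E)-2-iodoalk-2-ene; the trisubstituted olefins do not react.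

Step 6
Reactants: 10 tert-butyl{[(2E,6E,10E)-11-iodo-3,7-dimethyldodeca-2,6,10-trien-1-yl]oxy}dimethylsilane
Product: 11 (2E,6E,10E)-11-iodo-3,7-dimethyldodeca-2,6,10-trien-1-ol
Conditions: TBAF, THF, 0 °C → rt
Reagents that add atoms: none
Why: Fluoride-mediated desilylation frees the primary allylic alcohol and leaves the alkenyl iodide untouched.

Step 7
Reactants: 11 (2E,6E,10E)-11-iodo-3,7-dimethyldodeca-2,6,10-trien-1-ol
Product: 12 (2E,6E,10E)-11-iodo-3,7-dimethyldodeca-2,6,10-trienal
Conditions: MnO2, CH2Cl2, rt
Reagents that add atoms: none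
Why: Manganese dioxide oxidation is selective for the allylic alcohol and should stop at the conjugated aldehyde with the 2E geometry kept.

Step 8
Reactants: 13 3-[(tert-butyldimethylsilyl)oxy]propanal; 14 methyl acrylate
Product: 15 methyl 5-[(tert-butyldimethylsilyl)oxy]-3-hydroxy-2-methylidenepentanoate (racemic)
Conditions: DABCO, MeOH, rt
Reagents that add atoms: none
Why: Morita–Baylis–Hillman reaction: the ammonium enolate formed from DABCO and the acrylate adds to the aldehyde; the carbinol centre formed is racemic and is removed in the next step.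

Step 9
Reactants: 15 methyl 5-[(tert-butyldimethylsilyl)oxy]-3-hydroxy-2-methylidenepentanoate
Product: 16 methyl (2Z)-2-(bromomethyl)-5-[(tert-butyldimethylsilyl)oxy]pent-2-enoate
Conditions: NBS, Me2S, CH2Cl2, 0 °C → rt
Reagents that add atoms: N-bromosuccinimide, BrN1C(=O)CCC1=O
Why: The alkoxysulfonium salt formed with the bromodimethylsulfonium reagent is displaced by bromide in the SN2′ sense (allylic transposition), which should give the thermodynamically preferred (Z)-2-(bromomethyl)alk-2-enoate under conditions that spare the silyl ether.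

Step 10
Reactants: 12 (2E,6E,10E)-11-iodo-3,7-dimethyldodeca-2,6,10-trienal; 16 methyl (2Z)-2-(bromomethyl)-5-[(tert-butyldimethylsilyl)oxy]pent-2-enoate
Product: 20 (4S,5S)-4-{2-[(tert-butyldimethylsilyl)oxy]ethyl}-5-[(1E,5E,9E)-10-iodo-2,6-dimethylundeca-1,5,9-trien-1-yl]-3-methylideneoxolan-2-one, via allylchromium species 17 (not isolated), via silyl ether 18 (not isolated), via hydroxy ester 19 (not isolated)
Conditions: CrCl2 (10 mol %), chiral carbazole-bis(oxazoline) ligand (12 mol %, enantiomer giving 1S), Mn, Me3SiCl, iPr2NEt (cat.), THF, rt; then aq. citric acid, THF; then PPTS (cat.), CH2Cl2, rt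
Reagents that add atoms: none
Why: Chromium-catalysed enantioselective 2-(alkoxycarbonyl)allylation (Nozaki–Hiyama type, Mn as reductant, Me3SiCl for turnover): the (Z)-allylchromium 17 should add through its γ-carbon to the aldehyde in a closed chair transition state with the γ-substituent axial, giving the syn adduct (C1 and C14 set together, aldehyde face chosen by the ligand), and after desilylation the C1 hydroxyl closes the cis α-methylene-γ-lactone on the ester; without nickel the alkenyl iodide is inert.

Step 11
Reactants: 20 (4S,5S)-4-{2-[(tert-butyldimethylsilyl)oxy]ethyl}-5-[(1E,5E,9E)-10-iodo-2,6-dimethylundeca-1,5,9-trien-1-yl]-3-methylideneoxolan-2-one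
Product: 21 (4S,5S)-4-(2-hydroxyethyl)-5-[(1E,5E,9E)-10-iodo-2,6-dimethylundeca-1,5,9-trien-1-yl]-3-methylideneoxolan-2-one
Conditions: HF·pyridine, pyridine, THF, 0 °C → rt
Reagents that add atoms: none
Why: Buffered desilylation removes the primary silyl ether while the lactone, its exocyclic acrylate unit and the alkenyl iodide are inert.

Step 12
Reactants: 21 (4S,5S)-4-(2-hydroxyethyl)-5-[(1E,5E,9E)-10-iodo-2,6-dimethylundeca-1,5,9-trien-1-yl]-3-methylideneoxolan-2-one
Product: 22 2-{(2S,3S)-2-[(1E,5E,9E)-10-iodo-2,6-dimethylundeca-1,5,9-trien-1-yl]-4-methylidene-5-oxooxolan-3-yl}acetaldehyde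
Conditions: Dess–Martin periodinane, CH2Cl2, 0 °C → rt
Reagents that add atoms: none
Why: Dess–Martin oxidation gives the aldehyde under near-neutral conditions, and since C13 is a CH2 group there is no centre next to the aldehyde that could epimerise.

Step 13
Reactants: 22 2-{(2S,3S)-2-[(1E,5E,9E)-10-iodo-2,6-dimethylundeca-1,5,9-trien-1-yl]-4-methylidene-5-oxooxolan-3-yl}acetaldehyde
Product: 24 (1S,2E,6E,10E,12S,14S)-12-hydroxy-3,7,11-trimethyl-15-methylidene-17-oxabicyclo[12.3.0]heptadeca-2,6,10-trien-16-one, via alkenylchromium species 23 (not isolated)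
Conditions: CrCl2 (6 equiv), NiCl2 (0.1 equiv), chiral oxazoline–sulfonamide ligand (6.6 equiv, enantiomer giving 12S), Et3N (6.6 equiv), THF, slow addition of 22 to 2 mM, rt
Reagents that add atoms: none
Why: Nickel(0), formed from NiCl2 by Cr(II), inserts into the C11–I bond of the (E)-2-iodoalk-2-ene with retention and hands the alkenyl group to chromium(III), and the ligand-bound alkenylchromium 23 adds to the C12 aldehyde of the same molecule. This is an intramolecular Nozaki–Hiyama–Kishi reaction in its sulfonamide-ligand (asymmetric) variant, the established carbinol-forming macrocyclisation of iodoalkene aldehydes. The 14-membered carbocycle closes by C11–C12 bond formation in the 14-exo-trig mode (carbonyl oxygen outside the new ring, C10=C11 inside it with E geometry retained), under high dilution by slow addition. The one new stereocentre, C12 (S), should be set by the chromium-bound chiral ligand, which selects the aldehyde face; the lactone centres C14 and C1 are 1,3- and 1,4-related and are not relied on. The step needs chemoselectivity for the aldehyde over the lactone carbonyl, the acrylate-type C15=C17 unit and the allylic C1–O bond, which the low basicity and oxophilicity of alkenylchromium(III) secure, and the CH2 at C13 excludes epimerisation next to the aldehyde.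

Step 14
Reactants: 24 (1S,2E,6E,10E,12S,14S)-12-hydroxy-3,7,11-trimethyl-15-methylidene-17-oxabicyclo[12.3.0]heptadeca-2,6,10-trien-16-one
Product: 25 (1S,2E,6E,10S,11S,12S,14S)-10,11-epoxy-12-hydroxy-3,7,11-trimethyl-15-methylidene-17-oxabicyclo[12.3.0]heptadeca-2,6-dien-16-one
Conditions: Ti(OiPr)4 (1.1 equiv), L-(+)-diisopropyl tartrate (1.3 equiv), t-BuOOH (anhydrous), 4 Å MS, CH2Cl2, −25 °C
Reagents that add atoms: tert-butyl hydroperoxide, CC(C)(C)OO
Why: Sharpless asymmetric epoxidation in the matched sense: the (12S)-allylic alcohol is the fast-reacting antipode for the L-(+)-tartrate titanium complex, which should deliver oxygen to the C10=C11 face that gives the erythro epoxy alcohol (threo disfavoured by A(1,2) strain with the C11 methyl), setting C10 and C11, while the two other trisubstituted olefins and the acrylate unit lack a free allylic hydroxyl and are left.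

Step 15
Reactants: 25 (1S,2E,6E,10S,11S,12S,14S)-10,11-epoxy-12-hydroxy-3,7,11-trimethyl-15-methylidene-17-oxabicyclo[12.3.0]heptadeca-2,6-dien-16-one
Product: 26 (1S,2E,6E,10S,11R,12S,14S)-10,11-epoxy-3,7,11-trimethyl-15-methylidene-16-oxo-17-oxabicyclo[12.3.0]heptadeca-2,6-dien-12-yl acetate
Conditions: Ac2O, pyridine, DMAP (cat.), CH2Cl2, 0 °C → rt
Reagents that add atoms: acetic anhydride, CC(=O)OC(C)=O
Why: DMAP-catalysed acylation of the secondary alcohol proceeds without free alkoxide, so neither Payne rearrangement of the epoxy alcohol nor addition to the α-methylene lactone is expected; the C11 descriptor changes from S to R by priority only.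

**Compound list**

1 | geraniol, (2E)-3,7-dimethylocta-2,6-dien-1-ol | CC(C)=CCC/C(C)=C/CO | starting material
2 | tert-butyl{[(2E)-3,7-dimethylocta-2,6-dien-1-yl]oxy}dimethylsilane | CC(C)=CCC/C(C)=C/CO[Si](C)(C)C(C)(C)C | intermediate
3 | (2E,6E)-8-[(tert-butyldimethylsilyl)oxy]-2,6-dimethylocta-2,6-dien-1-ol | OC/C(C)=C/CC/C(C)=C/CO[Si](C)(C)C(C)(C)C | intermediate
4 | {[(2E,6E)-8-bromo-3,7-dimethylocta-2,6-dien-1-yl]oxy}(tert-butyl)dimethylsilane | BrC/C(C)=C/CC/C(C)=C/CO[Si](C)(C)C(C)(C)C | intermediate
5 | propyne | CC#C | starting material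
6 | 1,3-dilithiopropyne (formed in the flask) | [Li]CC#C[Li] | intermediate
7 | [(5E,9E)-11-[(tert-butyldimethylsilyl)oxy]-5,9-dimethylundeca-5,9-dien-1-yn-1-yl]lithium (formed in the flask) | [Li]C#CCC/C(C)=C/CC/C(C)=C/CO[Si](C)(C)C(C)(C)C | intermediate
8 | tert-butyl{[(2E,6E)-3,7-dimethyldodeca-2,6-dien-10-yn-1-yl]oxy}dimethylsilane | CC#CCC/C(C)=C/CC/C(C)=C/CO[Si](C)(C)C(C)(C)C | intermediate
9 | chlorido[(2E,6E,10E)-12-[(tert-butyldimethylsilyl)oxy]-6,10-dimethyldodeca-2,6,10-trien-2-yl]zirconocene (formed in the flask) | C/C(=C\CC/C(C)=C/CC/C(C)=C/CO[Si](C)(C)C(C)(C)C)[Zr](Cl)(C1C=CC=C1)C1C=CC=C1 | intermediate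
10 | tert-butyl{[(2E,6E,10E)-11-iodo-3,7-dimethyldodeca-2,6,10-trien-1-yl]oxy}dimethylsilane | C/C(I)=C\CC/C(C)=C/CC/C(C)=C/CO[Si](C)(C)C(C)(C)C | intermediate
11 | (2E,6E,10E)-11-iodo-3,7-dimethyldodeca-2,6,10-trien-1-ol | C/C(I)=C\CC/C(C)=C/CC/C(C)=C/CO | intermediate
12 | (2E,6E,10E)-11-iodo-3,7-dimethyldodeca-2,6,10-trienal | C/C(I)=C\CC/C(C)=C/CC/C(C)=C/C=O | intermediate
13 | 3-[(tert-butyldimethylsilyl)oxy]propanal | O=CCCO[Si](C)(C)C(C)(C)C | starting material
14 | methyl acrylate | C=CC(=O)OC | starting material
15 | methyl 5-[(tert-butyldimethylsilyl)oxy]-3-hydroxy-2-methylidenepentanoate (racemic) | C=C(C(=O)OC)C(O)CCO[Si](C)(C)C(C)(C)C | intermediate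
16 | methyl (2Z)-2-(bromomethyl)-5-[(tert-butyldimethylsilyl)oxy]pent-2-enoate | COC(=O)/C(CBr)=C/CCO[Si](C)(C)C(C)(C)C | intermediate
17 | (Z)-2-(methoxycarbonyl)allylchromium(III) species from 16, chiral ligand omitted (formed in the flask) | COC(=O)/C(C[Cr](Cl)Cl)=C/CCO[Si](C)(C)C(C)(C)C | intermediate
18 | O-trimethylsilyl ether of hydroxy ester 19 (formed in the flask) | COC(=O)C(=C)[C@H](CCO[Si](C)(C)C(C)(C)C)[C@@H](O[Si](C)(C)C)/C=C(\C)CC/C=C(\C)CC/C=C(\C)I | intermediate
19 | methyl (3S,4S,5E,9E,13E)-3-{2-[(tert-butyldimethylsilyl)oxy]ethyl}-4-hydroxy-14-iodo-6,10-dimethyl-2-methylidenepentadeca-5,9,13-trienoate (syn; formed in the flask) | COC(=O)C(=C)[C@H](CCO[Si](C)(C)C(C)(C)C)[C@@H](O)/C=C(\C)CC/C=C(\C)CC/C=C(\C)I | intermediate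
20 | (4S,5S)-4-{2-[(tert-butyldimethylsilyl)oxy]ethyl}-5-[(1E,5E,9E)-10-iodo-2,6-dimethylundeca-1,5,9-trien-1-yl]-3-methylideneoxolan-2-one (cis) | C=C1C(=O)O[C@@H](/C=C(\C)CC/C=C(\C)CC/C=C(\C)I)[C@H]1CCO[Si](C)(C)C(C)(C)C | intermediate
21 | (4S,5S)-4-(2-hydroxyethyl)-5-[(1E,5E,9E)-10-iodo-2,6-dimethylundeca-1,5,9-trien-1-yl]-3-methylideneoxolan-2-one | C=C1C(=O)O[C@@H](/C=C(\C)CC/C=C(\C)CC/C=C(\C)I)[C@H]1CCO | intermediate
22 | 2-{(2S,3S)-2-[(1E,5E,9E)-10-iodo-2,6-dimethylundeca-1,5,9-trien-1-yl]-4-methylidene-5-oxooxolan-3-yl}acetaldehyde | C=C1C(=O)O[C@@H](/C=C(\C)CC/C=C(\C)CC/C=C(\C)I)[C@H]1CC=O | intermediate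
23 | alkenylchromium(III) species from 22, chiral ligand omitted (formed in the flask) | C=C1C(=O)O[C@@H](/C=C(\C)CC/C=C(\C)CC/C=C(\C)[Cr](Cl)Cl)[C@H]1CC=O | intermediate
24 | (1S,2E,6E,10E,12S,14S)-12-hydroxy-3,7,11-trimethyl-15-methylidene-17-oxabicyclo[12.3.0]heptadeca-2,6,10-trien-16-one | C=C1C(=O)O[C@H]2/C=C(\C)CC/C=C(\C)CC/C=C(\C)[C@@H](O)C[C@@H]12 | intermediate
25 | (1S,2E,6E,10S,11S,12S,14S)-10,11-epoxy-12-hydroxy-3,7,11-trimethyl-15-methylidene-17-oxabicyclo[12.3.0]heptadeca-2,6-dien-16-one | C=C1C(=O)O[C@H]2/C=C(\C)CC/C=C(\C)CC[C@@H]3O[C@@]3(C)[C@@H](O)C[C@@H]12 | intermediate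
26 | (1S,2E,6E,10S,11R,12S,14S)-10,11-epoxy-3,7,11-trimethyl-15-methylidene-16-oxo-17-oxabicyclo[12.3.0]heptadeca-2,6-dien-12-yl acetate | C=C1C(=O)O[C@H]2/C=C(\C)CC/C=C(\C)CC[C@@H]3O[C@@]3(C)[C@@H](OC(C)=O)C[C@@H]12 | target

**Step count and risks**

Total step count: 15. Longest linear sequence: 13 steps (steps 1–7, then 10–15).

The three steps most likely to fail:

Step 10. The chromium catalyst may discriminate the faces of the β,β-disubstituted enal poorly (low enantiomeric purity), and the syn selectivity may leak if the allylchromium reacts through its E form or an open transition state.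

Step 13. Intermolecular coupling to dimers and oligomers, protodemetalation of 23, and attack on the wrong aldehyde face (C12 epimer) may compete. The fallback sets out from 22 and comes back at 24, separating ring closure from stereocontrol. Ring closure under ligand-free nickel/chromium conditions (CrCl2, cat. NiCl2, DMSO–THF, high dilution) gives the C12-epimeric macrocyclic alcohols F1. Dess–Martin oxidation converges them to the macrocyclic enone F2. Corey–Bakshi–Shibata reduction with the (R)-oxazaborolidine and catecholborane, the alkenyl residue acting as the large group, should return 24.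

Step 14. The bulky dimeric titanium–tartrate complex may not take up the secondary alkoxide held in the 14-membered ring, so that turnover stalls and the Lewis acid opens the oxirane. The fallback sets out from 24 and comes back at 25. It moves the stereocontrol from the catalyst to the substrate: vanadium-alkoxide-directed epoxidation (VO(acac)2, t-BuOOH, CH2Cl2) delivers oxygen syn to O12 from a small achiral metal centre, with the erythro preference imposed by A(1,2) strain from the C11 methyl. This fallback makes no new compound (F0).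

Further compounds
F1 | step 13 | (1S,2E,6E,10E,14S)-12-hydroxy-3,7,11-trimethyl-15-methylidene-17-oxabicyclo[12.3.0]heptadeca-2,6,10-trien-16-one, both C12 epimers | C=C1C(=O)O[C@H]2/C=C(\C)CC/C=C(\C)CC/C=C(\C)C(O)C[C@@H]12
F2 | step 13 | (1S,2E,6E,10E,14S)-3,7,11-trimethyl-15-methylidene-17-oxabicyclo[12.3.0]heptadeca-2,6,10-triene-12,16-dione | C=C1C(=O)O[C@H]2/C=C(\C)CC/C=C(\C)CC/C=C(\C)C(=O)C[C@@H]12
F0 | step 14 | none | none
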